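**Retrosynthetic overview**
- Last step: global debenzylation (BCl3/pentamethylbenzene) of a pentabenzyl precursor, so nothing reductive or hydrolytic touches the lactone, the two alkenes or the ester.
- Aryl–vinyl bond at C7 of the benzodioxinone: Heck disconnection to a 7-bromo-(Z)-3-arylidene-1,4-benzodioxin-2-one and the O-acryloyl derivative of tribenzyl (R)-danshensu.
- Exocyclic Z-alkene: aldol condensation of 7-bromo-1,4-benzodioxin-2(3H)-one with 3,4-bis(benzyloxy)benzaldehyde.
- Key step, and the only ring construction (done first): one-flask desymmetrisation of catechol with chloroacetyl chloride to the dioxinone ring, whose ether oxygen then directs bromination para to itself. The three benzene rings are bought.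

Assumption: sodium (R)-danshensu and 3,4-bis(benzyloxy)benzaldehyde are bought; the (R) centre of the target comes from the former and is never touched.

**Step 1**
Reactants: 1 catechol; 2 chloroacetyl chloride
Product: 5 7-bromo-1,4-benzodioxin-2(3H)-one, via 2-hydroxyphenyl chloroacetate 3 (not isolated), via unbrominated 1,4-benzodioxin-2(3H)-one 4 (not isolated)
Conditions: K2CO3 (2.2 equiv), MeCN, 0 → 60 °C; then Br2 (1.05 equiv), 0 °C → rt, same flask
Reagents that add atoms: bromine, BrBr
Why: O-acylation of one hydroxyl of C2v-symmetric catechol and intramolecular Williamson etherification (6-exo-tet) break the symmetry by turning the two oxygens into an ester oxygen and an ether oxygen, so the electrophilic aromatic bromination that follows goes para to the much more donating ether oxygen (C7), which is the substitution pattern of the target; no stereocentre is formed.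

**Step 2**
Reactants: 5 7-bromo-1,4-benzodioxin-2(3H)-one; 6 3,4-bis(benzyloxy)benzaldehyde
Product: 8 (3Z)-3-[3,4-bis(benzyloxy)benzylidene]-7-bromo-1,4-benzodioxin-2(3H)-one, via aldol adduct 7 (not isolated)
Conditions: TiCl4 (1.3 equiv), Et3N (1.5 equiv), CH2Cl2, −78 °C, then 6; H2O work-up; crude, TsOH·H2O (10 mol%), 1,2-dichloroethane, 60 °C
Reagents that add atoms: none
Why: Soft enolisation of the aryl lactone gives a titanium enolate that adds to the aldehyde (Ti-mediated crossed aldol addition), and acid-catalysed E1 dehydration through the 4-benzyloxybenzylic cation gives the conjugated alkene as the thermodynamically favoured Z isomer (aryl anti to the lactone carbonyl, as in aurones), the two stereocentres of 7 being destroyed.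

**Step 3**
Reactants: 9 sodium (2R)-3-(3,4-dihydroxyphenyl)-2-hydroxypropanoate (sodium (R)-danshensu)
Product: 10 benzyl (2R)-3-[3,4-bis(benzyloxy)phenyl]-2-hydroxypropanoate
Conditions: BnBr (3.3 equiv), K2CO3 (2.5 equiv), DMF, rt, argon
Reagents that add atoms: benzyl bromide, BrCc1ccccc1
Why: Carboxylate SN2 esterification and Williamson etherification of the two acidic phenols proceed with K2CO3 while the secondary alcohol is not deprotonated and stays free, and the bought (R) centre is not involved.

**Step 4**
Reactants: 10 benzyl (2R)-3-[3,4-bis(benzyloxy)phenyl]-2-hydroxypropanoate; 11 acryloyl chloride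
Product: 12 benzyl (2R)-2-(acryloyloxy)-3-[3,4-bis(benzyloxy)phenyl]propanoate
Conditions: Et3N (1.5 equiv), CH2Cl2, −20 → 0 °C
Reagents that add atoms: none
Why: O-acylation of the secondary alcohol with an acid chloride does not break the C–O bond at the stereocentre, so (R) is retained.

**Step 5**
Reactants: 8 (3Z)-3-[3,4-bis(benzyloxy)benzylidene]-7-bromo-1,4-benzodioxin-2(3H)-one; 12 benzyl (2R)-2-(acryloyloxy)-3-[3,4-bis(benzyloxy)phenyl]propanoate
Product: 13 benzyl (2R)-3-[3,4-bis(benzyloxy)phenyl]-2-{[(2E)-3-{(3Z)-3-[3,4-bis(benzyloxy)benzylidene]-2-oxo-2,3-dihydro-1,4-benzodioxin-7-yl}prop-2-enoyl]oxy}propanoate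
Conditions: Pd(P(t-Bu)3)2 (3 mol%), Cy2NMe (1.2 equiv), 1,4-dioxane, 50 °C
Reagents that add atoms: none
Why: Mizoroki–Heck reaction, in which oxidative addition of the aryl bromide to zerovalent palladium, syn insertion of the acrylate and syn β-hydride elimination give the E-cinnamate, while the hindered amine at 50 °C leaves the aryl lactone, the Z-enol ether and the α-acyloxy ester stereocentre intact.

**Step 6**
Reactants: 13 pentabenzyl precursor (name as in step 5)
Product: 14 (2R)-3-(3,4-dihydroxyphenyl)-2-{[(2E)-3-{(3Z)-3-[(3,4-dihydroxyphenyl)methylidene]-2-oxo-2,3-dihydro-1,4-benzodioxin-7-yl}prop-2-enoyl]oxy}propanoic acid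
Conditions: BCl3 (1 M in CH2Cl2, 12 equiv), pentamethylbenzene (15 equiv), CH2Cl2, −78 → 0 °C; H2O/THF quench
Reagents that add atoms: none
Why: Lewis-acid debenzylation with BCl3 and pentamethylbenzene as a non-basic benzyl cation scavenger removes the four aryl benzyl ethers and the benzyl ester without reduction or hydrolysis, so both alkenes, the aryl lactone, the cinnamate ester and the (R) centre survive.

**Compound list**
1 | catechol | Oc1ccccc1O | starting material
2 | chloroacetyl chloride | O=C(Cl)CCl | starting material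
3 | 2-hydroxyphenyl chloroacetate (forms in the flask) | O=C(CCl)Oc1ccccc1O | intermediate
4 | 1,4-benzodioxin-2(3H)-one (forms in the flask) | O=C1COc2ccccc2O1 | intermediate
5 | 7-bromo-1,4-benzodioxin-2(3H)-one | O=C1COc2ccc(Br)cc2O1 | intermediate
6 | 3,4-bis(benzyloxy)benzaldehyde | O=Cc1ccc(OCc2ccccc2)c(OCc2ccccc2)c1 | starting material
7 | 3-{[3,4-bis(benzyloxy)phenyl](hydroxy)methyl}-7-bromo-1,4-benzodioxin-2(3H)-one, racemic diastereomer mixture (crude) | O=C1Oc2cc(Br)ccc2OC1C(O)c1ccc(OCc2ccccc2)c(OCc2ccccc2)c1 | intermediate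
8 | (3Z)-3-[3,4-bis(benzyloxy)benzylidene]-7-bromo-1,4-benzodioxin-2(3H)-one | Brc1ccc2c(c1)OC(=O)/C(=C/c1ccc(OCc3ccccc3)c(OCc3ccccc3)c1)O2 | intermediate
9 | sodium (2R)-3-(3,4-dihydroxyphenyl)-2-hydroxypropanoate | [Na+].[O-]C(=O)[C@H](O)Cc1ccc(O)c(O)c1 | starting material
10 | benzyl (2R)-3-[3,4-bis(benzyloxy)phenyl]-2-hydroxypropanoate | O=C(OCc1ccccc1)[C@H](O)Cc1ccc(OCc2ccccc2)c(OCc2ccccc2)c1 | intermediate
11 | acryloyl chloride | C=CC(=O)Cl | starting material
12 | benzyl (2R)-2-(acryloyloxy)-3-[3,4-bis(benzyloxy)phenyl]propanoate | C=CC(=O)O[C@H](Cc1ccc(OCc2ccccc2)c(OCc2ccccc2)c1)C(=O)OCc1ccccc1 | intermediate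
13 | pentabenzyl precursor (full name in step 5) | O=C(/C=C/c1ccc2c(c1)OC(=O)/C(=C/c1ccc(OCc3ccccc3)c(OCc3ccccc3)c1)O2)O[C@H](Cc1ccc(OCc2ccccc2)c(OCc2ccccc2)c1)C(=O)OCc1ccccc1 | intermediate
14 | target (full name in step 6) | O=C(/C=C/c1ccc2c(c1)OC(=O)/C(=C/c1ccc(O)c(O)c1)O2)O[C@H](Cc1ccc(O)c(O)c1)C(=O)O | target

**Step count**
Total: 6 steps. Longest linear sequence: 4 steps (steps 1, 2, 5, 6; the branch through steps 3, 4, 5, 6 is equally long).

**Three steps most likely to fail**

Step 1. The risks are oligo-esters or incomplete ring closure in the one-flask annulation, and minor 5- or 6-bromo isomers. The fallback sets out from catechol 1 and makes the ether bond first: excess 1 is mono-alkylated with ethyl bromoacetate (K2CO3, acetone, reflux) to ethyl 2-(2-hydroxyphenoxy)acetate F1. F1 is closed by acid-catalysed transesterification (TsOH, toluene, reflux, ethanol distilled off) to lactone 4, which is now isolated and purified. Pure 4 is brominated separately (NBS, catalytic TfOH, MeCN), and the route is rejoined at 5.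

Step 2. The risks are self-condensation or opening of the aryl lactone and an E/Z mixture. The fallback sets out from 5 and replaces the aldol by a Horner–Wadsworth–Emmons olefination. Radical bromination at C3 (NBS, AIBN, PhCF3, reflux) gives racemic 3,7-dibromo-1,4-benzodioxin-2(3H)-one F2. Arbuzov reaction with P(OEt)3 at 90 °C gives racemic diethyl (7-bromo-2-oxo-2,3-dihydro-1,4-benzodioxin-3-yl)phosphonate F3. Olefination of F3 with aldehyde 6 (LiCl, DBU, MeCN, rt; catalytic I2 to converge on the Z isomer if needed) rejoins the route at 8.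

Step 6. The risks are incomplete cleavage of the benzyl ester, or damage to the lactone and enol ether when five benzyl groups must come off one large molecule. The fallback sets out from 8 and 12 and deprotects before the coupling. Compound 8 is debenzylated (BCl3, pentamethylbenzene, CH2Cl2, −78 °C) to (3Z)-7-bromo-3-(3,4-dihydroxybenzylidene)-1,4-benzodioxin-2(3H)-one F4. Compound 12 is debenzylated the same way (warming to 0 °C) to (2R)-2-(acryloyloxy)-3-(3,4-dihydroxyphenyl)propanoic acid F5. A Heck coupling of F4 with F5 under weak-base conditions that leave the phenols protonated (Pd(OAc)2, P(o-tol)3, NaOAc, DMF, 90 °C) gives 14 directly, so the route is rejoined at the target.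

**Further compounds**
F1 | step 1 | ethyl 2-(2-hydroxyphenoxy)acetate | CCOC(=O)COc1ccccc1O
F2 | step 2 | 3,7-dibromo-1,4-benzodioxin-2(3H)-one (racemic) | O=C1Oc2cc(Br)ccc2OC1Br
F3 | step 2 | diethyl (7-bromo-2-oxo-2,3-dihydro-1,4-benzodioxin-3-yl)phosphonate (racemic) | CCOP(=O)(OCC)C1Oc2ccc(Br)cc2OC1=O
F4 | step 6 | (3Z)-7-bromo-3-(3,4-dihydroxybenzylidene)-1,4-benzodioxin-2(3H)-one | Brc1ccc2c(c1)OC(=O)/C(=C/c1ccc(O)c(O)c1)O2
F5 | step 6 | (2R)-2-(acryloyloxy)-3-(3,4-dihydroxyphenyl)propanoic acid | C=CC(=O)O[C@H](Cc1ccc(O)c(O)c1)C(=O)O
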